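**Plan**

1. Retrosynthesis: the free acid is masked as a tert-butyl ester. The bond between ring carbon C2 (next to ring oxygen O1) and the first CH2 of the 14-oxopentadecyl chain is then cut to two N-acyloxyphthalimides, one from a ring C2-carboxylic acid and one from 15-oxohexadecanoic acid. The lactone is opened at O1–C5 (C5 from a vinyl group), and the C3–C4 bond is cut by an Ireland–Claisen retron to a crotyl malate.
2. Enabling feature: O1 of the five-membered lactone stabilises a radical at C2, so a C2-carboxyl group (C1 of malic acid) is a traceless handle. The ring holds C3-CO2tBu and C4-CH3 on one face, so the chain must enter trans to them.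
3. Forward order: (S)-malic acid → 1-benzyl 4-crotyl malate → dianionic Ireland–Claisen rearrangement (C3–C4 bond) → ozonolysis and lactol oxidation (lactone ring) → debenzylation and phthalimide ester → electrochemical doubly decarboxylative coupling (chain joined) → tert-butyl ester cleavage.
4. Stereochemistry: C3 comes from the (S)-carbinol of malic acid through the chelated dianion, and C4 from the (E)-olefin through the chair transition state. C2 is set by C3 and C4 in the radical coupling, after the malic acid stereocentre itself has been erased.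

Key step: step 11

Assumption: (2E)-but-2-en-1-ol of high geometric purity is used, because the olefin geometry is relayed into C4; ring atoms are numbered O1, C2 (chain), C3 (carboxyl), C4 (methyl), C5 (carbonyl) throughout.

**Route**

Step 1
Reactants: 1 (S)-malic acid
Product: 4 (3S)-4-(benzyloxy)-3-hydroxy-4-oxobutanoic acid, via anhydride 2 (not isolated), via trifluoroacetate 3 (not isolated)
Conditions: (CF3CO)2O, 0 °C → rt; evaporate; BnOH, rt; aq NaHCO3, then aq HCl
Reagents that add atoms: benzyl alcohol, OCc1ccccc1
Why: Cyclic anhydride formation followed by regioselective alcoholysis, in which the carbonyl next to the trifluoroacetoxy-bearing carbon of 2 is the more electrophilic, so benzyl alcohol should open the ring there, and the labile trifluoroacetate is hydrolysed on work-up without touching the stereocentre.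

Step 2
Reactants: 4 (3S)-4-(benzyloxy)-3-hydroxy-4-oxobutanoic acid; 5 (2E)-but-2-en-1-ol
Product: 6 1-benzyl 4-[(2E)-but-2-en-1-yl] (2S)-2-hydroxybutanedioate
Conditions: 5 (3 equiv), N,N'-diisopropylcarbodiimide, DMAP (5 mol%), CH2Cl2, 0 °C → rt
Reagents that add atoms: none
Why: Steglich esterification, in which the primary allylic alcohol in excess should outcompete the deactivated secondary hydroxyl of the α-hydroxy ester for the activated acid; no stereocentre is involved.

Step 3
Reactants: 6 1-benzyl 4-[(2E)-but-2-en-1-yl] (2S)-2-hydroxybutanedioate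
Product: 8 (2R,3R)-2-[(1S)-2-(benzyloxy)-1-hydroxy-2-oxoethyl]-3-methylpent-4-enoic acid, via chelated dianion 7 (not isolated)
Conditions: LiN(iPr)2 (2.3 equiv), THF, −78 °C → rt; then dilute aq HCl
Reagents that add atoms: none
Why: Dianionic Ireland–Claisen rearrangement, in which the lithium alkoxide locks the enolate in a six-membered chelate (enolate oxygen cis to the carbinol carbon), the crotyl group is delivered to the enolate face anti to the CO2Bn-bearing carbinol substituent as in a Fráter–Seebach alkylation (sets 2R), and the chair transition state relays the (E)-olefin geometry into the 3R methyl centre.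

Step 4
Reactants: 8 (2R,3R)-2-[(1S)-2-(benzyloxy)-1-hydroxy-2-oxoethyl]-3-methylpent-4-enoic acid
Product: 9 1-benzyl 4-tert-butyl (2S,3R)-3-[(2R)-but-3-en-2-yl]-2-hydroxybutanedioate
Conditions: tert-butyl 2,2,2-trichloroacetimidate (2.5 equiv), CH2Cl2/cyclohexane, rt
Reagents that add atoms: tert-butyl 2,2,2-trichloroacetimidate, CC(C)(C)OC(=N)C(Cl)(Cl)Cl
Why: Tert-butylation of a carboxylic acid by the trichloroacetimidate, promoted by the acid itself without a Lewis acid, which should leave the hindered secondary hydroxyl and the benzyl ester untouched.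

Step 5
Reactants: 9 1-benzyl 4-tert-butyl (2S,3R)-3-[(2R)-but-3-en-2-yl]-2-hydroxybutanedioate
Product: 12 2-benzyl 3-tert-butyl (2S,3R,4S)-4-methyl-5-oxotetrahydrofuran-2,3-dicarboxylate, via hydroxy aldehyde 10 (not isolated), via lactol 11 (not isolated)
Conditions: O3, CH2Cl2, −78 °C; Me2S, −78 °C → rt; concentrate; then TEMPO (10 mol%), PhI(OAc)2, CH2Cl2, rt
Reagents that add atoms: ozone, O=[O+][O-]
Why: Ozonolysis with reductive work-up gives the aldehyde, which the C2 hydroxyl should trap at once as the five-membered lactol (limiting enolisation of the α-methyl centre), and oxoammonium oxidation of the lactol closes the all-cis lactone without touching the three stereocentres.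

Step 6
Reactants: 12 2-benzyl 3-tert-butyl (2S,3R,4S)-4-methyl-5-oxotetrahydrofuran-2,3-dicarboxylate
Product: 13 (2S,3R,4S)-3-(tert-butoxycarbonyl)-4-methyl-5-oxotetrahydrofuran-2-carboxylic acid
Conditions: H2 (1 atm), Pd/C (10% Pd), EtOAc, rt
Reagents that add atoms: none
Why: Hydrogenolysis of the benzyl ester, to which the tert-butyl ester, the lactone and the stereocentres are inert.

Step 7
Reactants: 13 (2S,3R,4S)-3-(tert-butoxycarbonyl)-4-methyl-5-oxotetrahydrofuran-2-carboxylic acid
Product: 14 3-tert-butyl 2-(1,3-dioxoisoindolin-2-yl) (2S,3R,4S)-4-methyl-5-oxotetrahydrofuran-2,3-dicarboxylate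
Conditions: N-hydroxyphthalimide, N,N'-diisopropylcarbodiimide, DMAP (10 mol%), CH2Cl2, 0 °C → rt
Reagents that add atoms: N-hydroxyphthalimide, O=C1c2ccccc2C(=O)N1O
Why: Carbodiimide (Steglich-type) esterification gives the redox-active ester, and any C2 epimerisation is without consequence because C2 becomes a planar radical in step 11.

Step 8
Reactants: 15 15-hydroxypentadecanoic acid
Product: 17 16-hydroxyhexadecan-2-one, via trilithium gem-diolate 16 (not isolated)
Conditions: MeLi (3.3 equiv), THF, 0 °C → rt; inverse quench into ice-cold dilute aq HCl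
Reagents that add atoms: methyllithium, [Li]C
Why: Addition of methyllithium to a lithium carboxylate gives a gem-diolate that cannot collapse to the ketone before the inverse acidic quench, so the methyl ketone should form without over-addition.

Step 9
Reactants: 17 16-hydroxyhexadecan-2-one
Product: 18 15-oxohexadecanoic acid
Conditions: TEMPO (20 mol%), PhI(OAc)2 (2.2 equiv), MeCN/H2O (1:1), rt
Reagents that add atoms: water, O
Why: Oxoammonium (TEMPO) oxidation in aqueous acetonitrile takes the primary alcohol through the aldehyde hydrate to the acid and leaves the ketone untouched.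

Step 10
Reactants: 18 15-oxohexadecanoic acid
Product: 19 1,3-dioxoisoindolin-2-yl 15-oxohexadecanoate
Conditions: N-hydroxyphthalimide, N,N'-diisopropylcarbodiimide, DMAP (10 mol%), CH2Cl2, rt
Reagents that add atoms: N-hydroxyphthalimide, O=C1c2ccccc2C(=O)N1O
Why: Carbodiimide (Steglich-type) esterification with N-hydroxyphthalimide, as in step 7, under conditions that do not affect the ketone.

Step 11
Reactants: 14 3-tert-butyl 2-(1,3-dioxoisoindolin-2-yl) (2S,3R,4S)-4-methyl-5-oxotetrahydrofuran-2,3-dicarboxylate; 19 1,3-dioxoisoindolin-2-yl 15-oxohexadecanoate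
Product: 20 tert-butyl (2S,3R,4S)-4-methyl-5-oxo-2-(14-oxopentadecyl)tetrahydrofuran-3-carboxylate
Conditions: 19 (3 equiv), NiCl2·6H2O (20 mol%), 2,2′:6′,2″-terpyridine (20 mol%), AgNO3 (30 mol%), NMP, Mg anode, reticulated vitreous carbon cathode, undivided cell, constant current, rt; dilute aq HCl work-up
Reagents that add atoms: none
Why: Cathodically generated low-valent nickel, working at the silver-coated cathode formed from AgNO3, transfers single electrons to both N-acyloxyphthalimides, which fragment with loss of phthalimide anion and CO2 to the primary 14-oxopentadecyl radical and the secondary C2 radical of the lactone (stabilised by the lone pair of O1); nickel captures the two radicals in turn and the dialkylnickel species (formally trivalent nickel) reductively eliminates the C2–CH2 bond. The closest known reaction type is the nickel-electrocatalytic doubly decarboxylative C(sp3)–C(sp3) coupling of two redox-active esters, including α-oxygenated five-membered-ring esters that couple trans to a neighbouring substituent. No ring is closed. The only new stereocentre, C2, is controlled by the substrate: the radical is planar, and C3-CO2tBu and C4-CH3 both lie on one face of the lactone, so nickel capture and bond formation should take place on the opposite face and give the 2,3-trans (2S) product, whatever the C2 configuration of 14. The step needs cross- over homo-coupling and tolerance of the methyl ketone; the electronically different radicals (stabilised α-oxy secondary against unstabilised primary), a threefold excess of the cheap ester 19 and the mild cathodic potential should secure both.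

Step 12
Reactants: 20 tert-butyl (2S,3R,4S)-4-methyl-5-oxo-2-(14-oxopentadecyl)tetrahydrofuran-3-carboxylate
Product: 21 (2S,3R,4S)-4-methyl-5-oxo-2-(14-oxopentadecyl)tetrahydrofuran-3-carboxylic acid
Conditions: CF3CO2H/CH2Cl2 (1:4), 0 °C → rt
Reagents that add atoms: none
Why: Acidolysis of the tert-butyl ester through the tert-butyl cation, under conditions where the ketone, the lactone and the cis C3/C4 relationship (no enolisation) should be stable.

**Compound list**

1 | (S)-malic acid, (2S)-2-hydroxybutanedioic acid | OC(=O)C[C@H](O)C(=O)O | starting material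
2 | (3S)-2,5-dioxotetrahydrofuran-3-yl trifluoroacetate | O=C1C[C@H](OC(=O)C(F)(F)F)C(=O)O1 | intermediate
3 | (3S)-4-(benzyloxy)-4-oxo-3-(trifluoroacetoxy)butanoic acid | OC(=O)C[C@H](OC(=O)C(F)(F)F)C(=O)OCc1ccccc1 | intermediate
4 | (3S)-4-(benzyloxy)-3-hydroxy-4-oxobutanoic acid | OC(=O)C[C@H](O)C(=O)OCc1ccccc1 | intermediate
5 | (2E)-but-2-en-1-ol | C/C=C/CO | starting material
6 | 1-benzyl 4-[(2E)-but-2-en-1-yl] (2S)-2-hydroxybutanedioate | C/C=C/COC(=O)C[C@H](O)C(=O)OCc1ccccc1 | intermediate
7 | chelated dilithium alkoxide-enolate of 6 (enolate oxygen cis to the carbinol carbon) | [Li+].[Li+].[O-]/C(OC/C=C/C)=C\[C@H]([O-])C(=O)OCc1ccccc1 | intermediate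
8 | (2R,3R)-2-[(1S)-2-(benzyloxy)-1-hydroxy-2-oxoethyl]-3-methylpent-4-enoic acid | C=C[C@@H](C)[C@H]([C@H](O)C(=O)OCc1ccccc1)C(=O)O | intermediate
9 | 1-benzyl 4-tert-butyl (2S,3R)-3-[(2R)-but-3-en-2-yl]-2-hydroxybutanedioate | C=C[C@@H](C)[C@H]([C@H](O)C(=O)OCc1ccccc1)C(=O)OC(C)(C)C | intermediate
10 | 1-benzyl 4-tert-butyl (2S,3R)-2-hydroxy-3-[(2S)-1-oxopropan-2-yl]butanedioate | O=C[C@@H](C)[C@H]([C@H](O)C(=O)OCc1ccccc1)C(=O)OC(C)(C)C | intermediate
11 | 2-benzyl 3-tert-butyl (2S,3R,4S)-5-hydroxy-4-methyltetrahydrofuran-2,3-dicarboxylate (both anomers) | O=C(OCc1ccccc1)[C@H]1OC(O)[C@@H](C)[C@H]1C(=O)OC(C)(C)C | intermediate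
12 | 2-benzyl 3-tert-butyl (2S,3R,4S)-4-methyl-5-oxotetrahydrofuran-2,3-dicarboxylate | O=C(OCc1ccccc1)[C@H]1OC(=O)[C@@H](C)[C@H]1C(=O)OC(C)(C)C | intermediate
13 | (2S,3R,4S)-3-(tert-butoxycarbonyl)-4-methyl-5-oxotetrahydrofuran-2-carboxylic acid | OC(=O)[C@H]1OC(=O)[C@@H](C)[C@H]1C(=O)OC(C)(C)C | intermediate
14 | 3-tert-butyl 2-(1,3-dioxoisoindolin-2-yl) (2S,3R,4S)-4-methyl-5-oxotetrahydrofuran-2,3-dicarboxylate | O=C(ON1C(=O)c2ccccc2C1=O)[C@H]1OC(=O)[C@@H](C)[C@H]1C(=O)OC(C)(C)C | intermediate
15 | 15-hydroxypentadecanoic acid | OCCCCCCCCCCCCCCC(=O)O | starting material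
16 | trilithium 16-oxidohexadecane-2,2-diolate | [Li+].[Li+].[Li+].CC([O-])([O-])CCCCCCCCCCCCCC[O-] | intermediate
17 | 16-hydroxyhexadecan-2-one | CC(=O)CCCCCCCCCCCCCCO | intermediate
18 | 15-oxohexadecanoic acid | CC(=O)CCCCCCCCCCCCCC(=O)O | intermediate
19 | 1,3-dioxoisoindolin-2-yl 15-oxohexadecanoate | CC(=O)CCCCCCCCCCCCCC(=O)ON1C(=O)c2ccccc2C1=O | intermediate
20 | tert-butyl (2S,3R,4S)-4-methyl-5-oxo-2-(14-oxopentadecyl)tetrahydrofuran-3-carboxylate | CC(=O)CCCCCCCCCCCCC[C@@H]1OC(=O)[C@@H](C)[C@H]1C(=O)OC(C)(C)C | intermediate
21 | (2S,3R,4S)-4-methyl-5-oxo-2-(14-oxopentadecyl)tetrahydrofuran-3-carboxylic acid | CC(=O)CCCCCCCCCCCCC[C@@H]1OC(=O)[C@@H](C)[C@H]1C(=O)O | target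

**Count and risks**

Total step count: 12. Longest linear sequence: 9 steps (steps 1–7, 11, 12); the chain branch (steps 8–10) joins at step 11.

Steps most likely to fail:

Step 11. Homo-coupling of either radical may outrun cross-coupling, the secondary alkylnickel intermediate may undergo β-hydride elimination towards a butenolide, or the ketone may be reduced at the cathode. The fallback sets out from acid 13 (leaving out 14 and 19) and uses a metallaphotoredox decarboxylative C(sp3)–C(sp3) coupling of the free acid with a primary alkyl bromide. Ethyl acetoacetate is alkylated with an excess of 1,12-dibromododecane (K2CO3, acetone, reflux) to ethyl 2-acetyl-14-bromotetradecanoate F1, which is hydrolysed and decarboxylated (48% aq HBr, AcOH, reflux) to 15-bromopentadecan-2-one F2. Acid 13 and F2 are then coupled with Ir[dF(CF3)ppy]2(dtbbpy)PF6, NiCl2·glyme, 4,4′-dimethoxy-2,2′-bipyridine and K2CO3 in MeCN/H2O under blue light at rt. Photo-oxidation of the carboxylate of 13 should give the same C2 radical, which nickel should join to the alkyl group on the face trans to C3. The fallback comes back to the route at 20.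

Step 3. The dianion may decompose on warming (retro-aldol cleavage, ester exchange) before the [3,3] shift, or the facial and chair selectivity may erode. The fallback sets out from 4. Tert-butylation (tert-butyl 2,2,2-trichloroacetimidate, CH2Cl2) should give 1-benzyl 4-tert-butyl (2S)-2-hydroxybutanedioate F3. Fráter–Seebach allylation (LiN(iPr)2 2.2 equiv, allyl bromide, THF, −78 → −20 °C) should give 1-benzyl 4-tert-butyl (2S,3R)-2-hydroxy-3-(prop-2-en-1-yl)butanedioate F4. Ozonolysis and lactol oxidation as in step 5 should give 2-benzyl 3-tert-butyl (2S,3R)-5-oxotetrahydrofuran-2,3-dicarboxylate F5. Condensation with tert-butoxybis(dimethylamino)methane (toluene, 80 °C) should give 2-benzyl 3-tert-butyl (2S,3R,4E)-4-[(dimethylamino)methylidene]-5-oxotetrahydrofuran-2,3-dicarboxylate F6. Hydrogenation over Pd/C (H2, EtOAc/iPrOH) should convert the enamine carbon into the C4 methyl group with loss of dimethylamine and cleave the benzyl ester; hydrogen should be delivered to the face opposite the two cis carboxyl groups, which places the methyl cis to C3. The fallback comes back to the route at 13.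

Step 8. Over-addition to the tertiary alcohol may occur if ketone is set free while methyllithium is still present, and the lithium carboxylate may aggregate and react incompletely. The fallback sets out from 15. Amide coupling with N,O-dimethylhydroxylamine hydrochloride (EDC·HCl, HOBt, iPr2NEt, CH2Cl2) should give 15-hydroxy-N-methoxy-N-methylpentadecanamide F7. MeMgBr (3 equiv, THF, 0 °C) then forms a chelated tetrahedral adduct that releases the ketone only on work-up. The fallback comes back to the route at 17.

**Further compounds**

F1 | step 11 | ethyl 2-acetyl-14-bromotetradecanoate | CCOC(=O)C(C(C)=O)CCCCCCCCCCCCBr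
F2 | step 11 | 15-bromopentadecan-2-one | CC(=O)CCCCCCCCCCCCCBr
F3 | step 3 | 1-benzyl 4-tert-butyl (2S)-2-hydroxybutanedioate | CC(C)(C)OC(=O)C[C@H](O)C(=O)OCc1ccccc1
F4 | step 3 | 1-benzyl 4-tert-butyl (2S,3R)-2-hydroxy-3-(prop-2-en-1-yl)butanedioate | C=CC[C@H]([C@H](O)C(=O)OCc1ccccc1)C(=O)OC(C)(C)C
F5 | step 3 | 2-benzyl 3-tert-butyl (2S,3R)-5-oxotetrahydrofuran-2,3-dicarboxylate | O=C(OCc1ccccc1)[C@H]1OC(=O)C[C@H]1C(=O)OC(C)(C)C
F6 | step 3 | 2-benzyl 3-tert-butyl (2S,3R,4E)-4-[(dimethylamino)methylidene]-5-oxotetrahydrofuran-2,3-dicarboxylate | O=C(OCc1ccccc1)[C@H]1OC(=O)/C(=C/N(C)C)[C@H]1C(=O)OC(C)(C)C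
F7 | step 8 | 15-hydroxy-N-methoxy-N-methylpentadecanamide | CON(C)C(=O)CCCCCCCCCCCCCCO
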